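## Retrosynthetic overview
1. Target 17 comes from a δ-lactone (temporary ring A′, C3(=O)–O–C1). SmI2 cuts its C1–O bond in the last step, which frees the hindered C3 acid and the C1H2–C2 acid arm together.
2. The C12 carbinol comes from oxidation then reduction. The C13 vinyl group and the C12 oxygen come from epoxidation and vinyl opening of a cyclic enol ether.
3. Key step: the acyclic bromo ester 8 gives tricycle 10 in one radical–polar crossover cascade. Ring order: A′ (C4–C5), then B (C10–C9), then C (C8–O).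
4. Compound 8 comes from 2-bromoisobutyryl bromide and the (S)-α-hydroxy ester 6. Ester 6 comes from enal 2 and tert-butyl isocyanide, and 2 comes from (E)-geranylacetone.

Assumption: labdane numbering is used throughout (C2 and C3 are the two carboxyl carbons; C20, C17 and C16 are the methyl groups on C10, C8 and C13), and geranylacetone is bought as the pure (E)-isomer.

## Route

Step 1
Reactants: 1 (E)-geranylacetone
Product: 2 (2E,6E)-2,6-dimethyl-10-oxoundeca-2,6-dienal
Conditions: SeO2 (1.1 equiv), 1,4-dioxane, 70 °C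
Reagents that add atoms: selenium dioxide O=[Se]=O
Why: Riley allylic oxidation (ene reaction, then [2,3]-sigmatropic shift of the allylseleninic acid) attacks only the (E)-methyl group of the more accessible terminal trisubstituted alkene, so the enal is (E) and no stereocentre is formed.

Step 2
Reactants: 2 (2E,6E)-2,6-dimethyl-10-oxoundeca-2,6-dienal; 3 tert-butyl isocyanide
Product: 6 methyl (2S,3E,7E)-2-hydroxy-3,7-dimethyl-11-oxododeca-3,7-dienoate, via imidoyl chloride 4 (not isolated), via methyl imidate 5 (not isolated)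
Conditions: SiCl4 (1.1 equiv), 3 (1.2 equiv, slow addition), chiral 2,2'-diamino-1,1'-binaphthyl-derived bisphosphoramide (5 mol %, antipode giving Re-face attack), CH2Cl2, −74 °C; then MeOH, −74 °C → rt; then sat. aq NaHCO3
Reagents that add atoms: tert-butyl isocyanide 3 [C-]#[N+]C(C)(C)C; methanol CO; water O
Why: In this Lewis-base-activated SiCl4 Passerini-type α-addition the chiral phosphoramide-bound silyl cation binds only the aldehyde (the methyl ketone is inert), the isocyanide carbon (future C2) attacks the Re face to set C1 as (S), and methanolysis followed by hydrolysis of the imidoyl chloride gives the methyl ester.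

Step 3
Reactants: 6 methyl (2S,3E,7E)-2-hydroxy-3,7-dimethyl-11-oxododeca-3,7-dienoate; 7 2-bromo-2-methylpropanoyl bromide
Product: 8 methyl (2S,3E,7E)-2-[(2-bromo-2-methylpropanoyl)oxy]-3,7-dimethyl-11-oxododeca-3,7-dienoate
Conditions: 7 (1.3 equiv), pyridine (2 equiv), DMAP (5 mol %), CH2Cl2, 0 °C → rt
Reagents that add atoms: 2-bromo-2-methylpropanoyl bromide 7 CC(C)(Br)C(=O)Br
Why: DMAP-catalysed O-acylation of the secondary alcohol brings in C3, C4 and both C4 methyl groups without touching the C1 stereocentre.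

Step 4 (key step)
Reactants: 8 methyl (2S,3E,7E)-2-[(2-bromo-2-methylpropanoyl)oxy]-3,7-dimethyl-11-oxododeca-3,7-dienoate
Product: 10 methyl (1S,5S,8S,9S,10R)-8,13-epoxy-3-oxo-2-oxa-14,15-dinorlabd-12-ene-1-carboxylate (tricyclic enol ether δ-lactone), via tricyclic oxocarbenium bromide 9 (not isolated)
Conditions: Ir(ppy)3 (1 mol %), 2,6-lutidine (1.5 equiv), MeCN (0.005 M), blue LEDs (450 nm), 60 °C
Reagents that add atoms: none
Why: Proposed new method: photoexcited Ir(ppy)3 reduces the tertiary C–Br bond to the C4 α-ester radical, which closes 6-endo on C5 (the C10 methyl blocks the 5-exo mode, and the C1 ester group sits equatorial so that C1 selects the alkene face), the ring-held tertiary C10 radical then adds 6-endo to the (E)-C8=C9 alkene through a chair (trans fusion, C20 axial, H9 anti to C20), tetravalent iridium oxidises the tertiary C8 radical to the cation, the ketone oxygen captures it from the face away from the axial C20 methyl, and lutidine removes H12, so that C5, C10, C9 and C8 all derive from C1 and any minor diastereomer is removed by chromatography before C1 is erased; the closest known reaction types are manganese triacetate radical polyene cyclisations of α-methyl β-keto esters, atom-transfer radical lactonisations of allyl α-halo esters, photoredox radical–polar crossover, and the acid cyclisation of geranylacetone that ends on the ketone oxygen.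

Step 5
Reactants: 10 tricyclic enol ether δ-lactone; 11 vinylmagnesium bromide
Product: 13 methyl (1S,5S,8S,9S,10R,12R,13S)-8,13-epoxy-12-hydroxy-3-oxo-2-oxalabd-14-ene-1-carboxylate, via glycal-type epoxide 12 (not isolated)
Conditions: DMDO (1.2 equiv), acetone/CH2Cl2, −78 → 0 °C, evaporate cold; then 11 (2.5 equiv), CuBr·SMe2 (10 mol %), THF, −78 → −40 °C; aq NH4Cl
Reagents that add atoms: dimethyldioxirane CC1(C)OO1; vinylmagnesium bromide 11 C=C[Mg]Br
Why: The only alkene is epoxidised from the face opposite the axial C17 and C20 methyl groups, and the copper-modified Grignard reagent then opens the anomeric epoxide anti (trans-diaxially) at the tertiary C13, as in C-glycoside synthesis from glycal epoxides, which places the vinyl group axial (13S) and leaves the C12 oxygen on the opposite face (12R), while the hindered lactone and ester survive at low temperature.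

Step 6
Reactants: 13 methyl (1S,5S,8S,9S,10R,12R,13S)-8,13-epoxy-12-hydroxy-3-oxo-2-oxalabd-14-ene-1-carboxylate
Product: 14 methyl (1S,5S,8S,9S,10R,13S)-8,13-epoxy-3,12-dioxo-2-oxalabd-14-ene-1-carboxylate
Conditions: Pr4N[RuO4] (5 mol %), NMO (1.5 equiv), 4 Å MS, CH2Cl2, rt
Reagents that add atoms: none
Why: Ley–Griffith oxidation converts the axial secondary alcohol into the ketone under neutral conditions that leave the vinyl group, lactone and ester alone, and the quaternary C13 cannot epimerise or let the alkene move into conjugation.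

Step 7
Reactants: 14 methyl (1S,5S,8S,9S,10R,13S)-8,13-epoxy-3,12-dioxo-2-oxalabd-14-ene-1-carboxylate
Product: 15 methyl (1S,5S,8S,9S,10R,12S,13S)-8,13-epoxy-12-hydroxy-3-oxo-2-oxalabd-14-ene-1-carboxylate
Conditions: NaBH4 (1.2 equiv), CeCl3·7H2O (1.2 equiv), MeOH, −40 °C
Reagents that add atoms: none
Why: In this Luche reduction the small hydride attacks axially from the face opposite the axial C13 vinyl group (only H9 lies there) and gives the equatorial (12S)-alcohol cis to the vinyl group, while the esters are too slow to react at this temperature.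

Step 8
Reactants: 15 methyl (1S,5S,8S,9S,10R,12S,13S)-8,13-epoxy-12-hydroxy-3-oxo-2-oxalabd-14-ene-1-carboxylate
Product: 17 (5S,8S,9S,10R,12S,13S)-8,13-epoxy-12-hydroxy-2,3-secolabd-14-ene-2,3-dioic acid, via monomethyl ester 16 (not isolated)
Conditions: SmI2 (3 equiv), THF/HMPA (10:1), MeOH (3 equiv), 0 °C; then aq LiOH, 45 °C; then 1 M HCl to pH 3
Reagents that add atoms: lithium hydroxide [Li+].[OH-]
Why: In this SmI2 reductive α-deoxygenation of an α-acyloxy ester, electron transfer to the methyl ester expels the lactone carboxylate from C1 and the samarium enolate is protonated to the CH2CO2Me arm, which erases the auxiliary C1 centre and frees the hindered C3 acid without hydrolysis at that site, after which ordinary saponification of the remaining primary-alkyl ester gives the diacid with no other stereocentre touched.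

## Compound list
1 | (E)-geranylacetone, (5E)-6,10-dimethylundeca-5,9-dien-2-one | CC(=O)CC/C=C(\C)CCC=C(C)C | starting material
2 | (2E,6E)-2,6-dimethyl-10-oxoundeca-2,6-dienal | CC(=O)CC/C=C(\C)CC/C=C(\C)C=O | intermediate
3 | tert-butyl isocyanide | [C-]#[N+]C(C)(C)C | starting material
4 | (2S,3E,7E)-N-tert-butyl-3,7-dimethyl-11-oxo-2-(trichlorosilyloxy)dodeca-3,7-dienimidoyl chloride | CC(C)(C)N=C(Cl)[C@@H](O[Si](Cl)(Cl)Cl)/C(C)=C/CC/C(C)=C/CCC(C)=O | intermediate (not isolated)
5 | methyl (2S,3E,7E)-N-tert-butyl-2-hydroxy-3,7-dimethyl-11-oxododeca-3,7-dienimidate | COC(=NC(C)(C)C)[C@@H](O)/C(C)=C/CC/C(C)=C/CCC(C)=O | intermediate (not isolated)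
6 | methyl (2S,3E,7E)-2-hydroxy-3,7-dimethyl-11-oxododeca-3,7-dienoate | COC(=O)[C@@H](O)/C(C)=C/CC/C(C)=C/CCC(C)=O | intermediate
7 | 2-bromo-2-methylpropanoyl bromide | CC(C)(Br)C(=O)Br | starting material
8 | methyl (2S,3E,7E)-2-[(2-bromo-2-methylpropanoyl)oxy]-3,7-dimethyl-11-oxododeca-3,7-dienoate | COC(=O)[C@@H](OC(=O)C(C)(C)Br)/C(C)=C/CC/C(C)=C/CCC(C)=O | intermediate
9 | tricyclic oxocarbenium bromide (C13=O+ form of 10, C12 still CH2) | CC1=[O+][C@@]2(C)CC[C@@H]3C(C)(C)C(=O)O[C@H](C(=O)OC)[C@@]3(C)[C@@H]2CC1.[Br-] | intermediate (not isolated)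
10 | methyl (1S,5S,8S,9S,10R)-8,13-epoxy-3-oxo-2-oxa-14,15-dinorlabd-12-ene-1-carboxylate | CC1=CC[C@H]2[C@]3(C)[C@@H](C(=O)OC)OC(=O)C(C)(C)[C@H]3CC[C@]2(C)O1 | intermediate
11 | vinylmagnesium bromide | C=C[Mg]Br | starting material
12 | (12R,13S)-12,13-epoxide of 10 (oxirane on the face opposite C17 and C20) | C[C@]12O[C@@]3(C)CC[C@@H]4C(C)(C)C(=O)O[C@H](C(=O)OC)[C@@]4(C)[C@@H]3C[C@H]1O2 | intermediate (not isolated)
13 | methyl (1S,5S,8S,9S,10R,12R,13S)-8,13-epoxy-12-hydroxy-3-oxo-2-oxalabd-14-ene-1-carboxylate | C=C[C@]1(C)O[C@@]2(C)CC[C@@H]3C(C)(C)C(=O)O[C@H](C(=O)OC)[C@@]3(C)[C@@H]2C[C@H]1O | intermediate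
14 | methyl (1S,5S,8S,9S,10R,13S)-8,13-epoxy-3,12-dioxo-2-oxalabd-14-ene-1-carboxylate | C=C[C@]1(C)O[C@@]2(C)CC[C@@H]3C(C)(C)C(=O)O[C@H](C(=O)OC)[C@@]3(C)[C@@H]2CC1=O | intermediate
15 | methyl (1S,5S,8S,9S,10R,12S,13S)-8,13-epoxy-12-hydroxy-3-oxo-2-oxalabd-14-ene-1-carboxylate | C=C[C@]1(C)O[C@@]2(C)CC[C@@H]3C(C)(C)C(=O)O[C@H](C(=O)OC)[C@@]3(C)[C@@H]2C[C@@H]1O | intermediate
16 | (5S,8S,9S,10R,12S,13S)-8,13-epoxy-12-hydroxy-2,3-secolabd-14-ene-2,3-dioic acid 2-methyl ester | C=C[C@]1(C)O[C@@]2(C)CC[C@H](C(C)(C)C(=O)O)[C@@](C)(CC(=O)OC)[C@@H]2C[C@@H]1O | intermediate (not isolated)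
17 | (5S,8S,9S,10R,12S,13S)-8,13-epoxy-12-hydroxy-2,3-secolabd-14-ene-2,3-dioic acid (CNP0325408.2) | C=C[C@]1(C)O[C@@]2(C)CC[C@H](C(C)(C)C(=O)O)[C@@](C)(CC(=O)O)[C@@H]2C[C@@H]1O | target

## Step count and risks
Total step count: 8. Longest linear sequence: 8 (from 1).

**Most likely to fail, first: step 4.**
- Failure mode: the ester tether must reach its less populated s-cis rotamer before the hindered 6-endo closure can occur. Debromination or a poor C1-to-C5 relay could win.
- The fallback sets out from 6 and comes back at 17. It makes the C4–C5 bond by a pericyclic reaction and closes only rings B and C by a cation.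
- Heating 6 with trimethyl orthoisobutyrate and catalytic propionic acid at 140 °C is a Johnson–Claisen rearrangement through a chair transition state, with C1-to-C5 chirality transfer. It gives dimethyl (3S,4E)-2,2,4-trimethyl-3-[(3E)-3-methyl-7-oxooct-3-enyl]hex-4-enedioate F1.
- Catalytic HNTf2 in CH2Cl2 at −40 °C cycloisomerises F1. This is an enoate-initiated cation–olefin closure ended by the ketone oxygen, and any C10 epimer is separated. The product is the bicyclic enol ether dimethyl ester F2.
- DMDO gives the 12,13-epoxide diester F3.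
- The copper-modified vinyl Grignard reagent gives the (12R)-alcohol diester F4.
- Pr4N[RuO4]/NMO gives the 12-ketone diester F5.
- NaBH4/CeCl3·7H2O gives the dimethyl ester of the target F6.
- LiI in refluxing pyridine removes both methyl groups by SN2 dealkylation and gives 17.

**Second: step 5.**
- Failure mode: the nucleophile must enter at a tertiary anomeric carbon on the face that carries the axial C17 methyl group. The epoxide could also rearrange by hydride shift.
- The fallback sets out from 10 (through 12) and comes back at 13. It brings the two carbons in as a slim, linear sp nucleophile and adjusts the oxidation level afterwards.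
- Epoxide 12 is opened with ethynylmagnesium bromide in THF at −78 → −20 °C. This gives methyl (1S,5S,8S,9S,10R,12R,13S)-8,13-epoxy-12-hydroxy-3-oxo-2-oxalabd-14-yne-1-carboxylate F7.
- Semihydrogenation of F7 (H2, Pd/CaCO3 poisoned with Pb(OAc)2, quinoline) gives 13.

**Third: step 2.**
- Failure mode: an aliphatic α-methyl enal may give only moderate enantioselectivity.
- The fallback sets out from 2 and comes back at 6. It uses cyanide as the C2 synthon under enzyme control.
- (S)-Hydroxynitrile lyase from Hevea brasiliensis with HCN (citrate buffer pH 5 / MTBE, 0 °C) gives (2S,3E,7E)-2-hydroxy-3,7-dimethyl-11-oxododeca-3,7-dienenitrile F8.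
- A Pinner reaction (HCl, MeOH, 0 °C) gives the methyl imidate hydrochloride F9.
- Water hydrolyses F9 to 6.

Further compounds
F1 | step 4 | dimethyl (3S,4E)-2,2,4-trimethyl-3-[(3E)-3-methyl-7-oxooct-3-enyl]hex-4-enedioate | COC(=O)/C=C(\C)[C@H](CC/C(C)=C/CCC(C)=O)C(C)(C)C(=O)OC
F2 | step 4 | dimethyl (5S,8S,9S,10R)-8,13-epoxy-14,15-dinor-2,3-secolabd-12-ene-2,3-dioate | CC1=CC[C@H]2[C@](C)(CC(=O)OC)[C@@H](C(C)(C)C(=O)OC)CC[C@]2(C)O1
F3 | step 4 | (12R,13S)-12,13-epoxide of F2 | C[C@]12O[C@@]3(C)CC[C@H](C(C)(C)C(=O)OC)[C@@](C)(CC(=O)OC)[C@@H]3C[C@H]1O2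
F4 | step 4 | dimethyl (5S,8S,9S,10R,12R,13S)-8,13-epoxy-12-hydroxy-2,3-secolabd-14-ene-2,3-dioate | C=C[C@]1(C)O[C@@]2(C)CC[C@H](C(C)(C)C(=O)OC)[C@@](C)(CC(=O)OC)[C@@H]2C[C@H]1O
F5 | step 4 | dimethyl (5S,8S,9S,10R,13S)-8,13-epoxy-12-oxo-2,3-secolabd-14-ene-2,3-dioate | C=C[C@]1(C)O[C@@]2(C)CC[C@H](C(C)(C)C(=O)OC)[C@@](C)(CC(=O)OC)[C@@H]2CC1=O
F6 | step 4 | dimethyl (5S,8S,9S,10R,12S,13S)-8,13-epoxy-12-hydroxy-2,3-secolabd-14-ene-2,3-dioate | C=C[C@]1(C)O[C@@]2(C)CC[C@H](C(C)(C)C(=O)OC)[C@@](C)(CC(=O)OC)[C@@H]2C[C@@H]1O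
F7 | step 5 | methyl (1S,5S,8S,9S,10R,12R,13S)-8,13-epoxy-12-hydroxy-3-oxo-2-oxalabd-14-yne-1-carboxylate | C#C[C@]1(C)O[C@@]2(C)CC[C@@H]3C(C)(C)C(=O)O[C@H](C(=O)OC)[C@@]3(C)[C@@H]2C[C@H]1O
F8 | step 2 | (2S,3E,7E)-2-hydroxy-3,7-dimethyl-11-oxododeca-3,7-dienenitrile | N#C[C@@H](O)/C(C)=C/CC/C(C)=C/CCC(C)=O
F9 | step 2 | methyl (2S,3E,7E)-2-hydroxy-3,7-dimethyl-11-oxododeca-3,7-dienimidate hydrochloride | COC(=[NH2+])[C@@H](O)/C(C)=C/CC/C(C)=C/CCC(C)=O.[Cl-]
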